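## Structural features

The target 10 (C19H20O8) consists of two identical benzene rings, ring A and ring B, joined only through one sp3 methylene carbon. It has no stereocentre, and the two halves are related by symmetry. Each ring is hexasubstituted. In the chain numbering used throughout it reads C1(OH), C2(CH2 bridge), C3(OH), C4(CH3), C5(OH), C6(acetyl, C7=O and C8H3), so oxygen stands on every second carbon from C1 to C7. The fragile parts are the electron-rich phloroglucinol rings, which oxidize readily as phenolates in air, and the two aryl–CH2 bonds, which can reopen by ipso protonation or by retro-Michael cleavage of a keto tautomer. The real difficulty is connectivity: twelve substituted ring positions, three different carbon substituents in a fixed order between the hydroxyl groups of each ring, and exactly one bridge without oligomer formation. The key step exploits the fact that C1 to C8 of each ring form a folded 1,3,5,7-tetracarbonyl chain closed by the C6–C1 bond. If C1 is bound to the oxygen on C5 instead of to C6, the same chain is a 6-(2-oxopropyl)-4-hydroxy-2-pyrone, so 10 is a constitutional isomer of the methylene-bridged bis(2-pyrone) 8. The two alkyl substituents help: the bridge on C2 shuts off the competing aldol aromatization (C2 to C7), and the methyl on C4 (C5 of the pyrone) leaves C3 of the pyrone as the only nucleophilic ring carbon when the bridge is laid down.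

## Logic of the disconnections

**10 to 8 (through 9).** The C6–C1 bond is cut in ring A and in ring B, and each C1 is rejoined to the oxygen on C5. This is the one ring bond whose formation is a Claisen acylation of a doubly activated carbon (C6, between C5=O and C7=O). The cut turns two hexasubstituted benzenes into two lactone rings of the same formula, needs no protecting group, and keeps the air-sensitive polyphenol out of every earlier step. The forward step must follow the Claisen mode rather than an aldol mode, must run twice in one molecule, and must not lose the bridge.

**8 to 5 and 6.** Both bonds from the bridge carbon to pyrone C3 are cut. C3 is the enol carbon of a vinylogous acid and the only free ring position, so the symmetric dimer falls into two identical halves and one C1 unit. The forward step must prefer ring C3 over the side-chain CH2 of 5.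

**5 to 4 and 2.** The side-chain bond between the CH2 on pyrone C6 and the ketone carbon (C6–C7 in chain numbering) is cut. This removes the only base-sensitive ketone and leaves a simple dimethylpyrone. The forward step requires regioselective deprotonation of the 6-methyl group in the presence of the 5-methyl group.

**4 to 3.** The lactone bond O1–C2 is cut, which gives an open-chain 3,5-dioxo ester. The forward closure must go through oxygen, which mild base secures.

**3 to 1 and 2.** The C4–C5 bond of the dioxo ester is cut, which gives two commercial compounds. The forward step requires acylation at the γ-carbon of 1 and not at its α-carbon, which dianion formation secures.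

## Other disconnections considered

Alternative 1: This is the first disconnection that comes to mind. Both aryl–CH2 bonds of 10 are cut. In the forward key step, two molecules of 1-(2,4,6-trihydroxy-3-methylphenyl)ethanone A1 condense with 6 through the ortho-quinone methide A3. A1 comes from Friedel–Crafts acetylation of 2-methylbenzene-1,3,5-triol A2.
- This plan is shorter and would be the practical choice.
- It is set aside because it is the default disconnection. The substitution pattern of both rings is bought with A2 and not constructed.
- A2 offers two equivalent free positions, so monoacylation must be stopped before diacylation.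
- The bridge is made on the most electron-rich and most oxidizable species of the whole sequence, under conditions in which bridge formation is reversible.

Alternative 2: The bonds C1–C2 and C4–C5 are cut in both rings, together with the C6–acetyl bonds. The bridge and both methyl groups then belong to one open chain, nonane-3,7-dione A4. The forward key step is a two-directional (3+3) cyclization of A4 with malonyl dichloride A5 to 2,2'-methylenebis(4-methylbenzene-1,3,5-triol) A6, followed by double Friedel–Crafts acetylation.
- The bridge is never made on a ring, which is attractive.
- The α-carbons of A4 are only singly activated, so closure through the enol oxygen should outrun closure through carbon.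
- Correcting that by a later isomerization would need the anion of an unactivated alkyl group, under far harsher conditions than the doubly activated C6 of 9 requires.
- The acetyl groups are not placed by the ring construction. They would have to be added with a Lewis acid to A6, whose bridge is the part most prone to ipso protonation and cleavage.
- A4 must itself be made, so no step is saved.

Alternative 3: Only one aryl–CH2 bond is cut, and the bridge is read as a former ring methyl group. This is a union of two carbons of like polarity. In the forward key step, 1-(2,4,6-trihydroxy-3,5-dimethylphenyl)ethanone A7 is dehydrogenated by a high-potential quinone oxidant to the ortho-quinone methide A3, which is trapped by A1.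
- The plan needs two different monomers and so gives up the symmetry of 10.
- The oxidant has no structural basis for distinguishing the methyl groups of A7, A1 and 10, all of which sit between phenolic hydroxyl groups. Over-oxidation and chain growth are therefore built into the mechanism.
- A3 can also consume itself by hetero-Diels–Alder dimerization.

Key step: step 5

Assumption: all 1,3-dicarbonyl compounds and pyrones are drawn in one tautomeric form. The enolizable stereocentres of 3 and 9 are left undefined because they are configurationally labile and disappear later. The target has no stereocentre.

## Steps

Step 1
Reactants: 1 methyl 3-oxopentanoate; 2 N-methoxy-N-methylacetamide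
Product: 3 methyl 4-methyl-3,5-dioxohexanoate
Conditions: NaH (1.1 equiv), THF, 0 °C; n-BuLi (1.05 equiv), 0 °C; 2, 0 °C to rt; aq. HCl
Reagents that add atoms: none
Why: γ-Acylation of a β-keto ester dianion combined with the Weinreb ketone synthesis: the last-formed and most basic carbanion (C4 of 1) attacks the amide, and the chelated tetrahedral adduct should survive until the quench, so that double addition and proton transfer from the more acidic product are avoided. The new C4 centre lies between two carbonyl groups, is labile and becomes sp2 in step 2.

Step 2
Reactants: 3 methyl 4-methyl-3,5-dioxohexanoate
Product: 4 4-hydroxy-5,6-dimethyl-2H-pyran-2-one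
Conditions: DBU (1.2 equiv), toluene, reflux; 1 M HCl
Reagents that add atoms: none
Why: Base-induced enol lactonization of a 3,5-dioxo ester: the C5 enolate oxygen attacks the ester in a 6-exo-trig closure with loss of methanol, and the conjugated 4-hydroxy-2-pyrone, held as its amidinium salt, is the thermodynamic sink. Closure through the terminal methyl carbon would need a far stronger base and should not compete.

Step 3
Reactants: 4 4-hydroxy-5,6-dimethyl-2H-pyran-2-one; 2 N-methoxy-N-methylacetamide
Product: 5 4-hydroxy-5-methyl-6-(2-oxopropyl)-2H-pyran-2-one
Conditions: lithium diisopropylamide (2.3 equiv), THF, −78 to −30 °C; 2, −78 to 0 °C; 1 M HCl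
Reagents that add atoms: none
Why: Vinylogous Claisen-type acylation of a 4-hydroxy-6-methyl-2-pyrone dianion, again stopped at the ketone stage by the Weinreb adduct. After the hydroxyl proton, only the 6-CH3 gives an anion conjugated through C6=C5 and C4=C3 to the lactone carbonyl, whereas an anion on the 5-CH3 cannot reach any carbonyl group. The exocyclic carbanion is the most nucleophilic site of the dianion.

Step 4
Reactants: 5 4-hydroxy-5-methyl-6-(2-oxopropyl)-2H-pyran-2-one (2 equiv); 6 formaldehyde
Product: 8 3,3'-methylenebis[4-hydroxy-5-methyl-6-(2-oxopropyl)-2H-pyran-2-one], via methylidene pyrandione 7 (not isolated)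
Conditions: 37% aq. CH2O (0.5 equiv), EtOH, 60 °C to reflux, no added base
Reagents that add atoms: none
Why: Knoevenagel condensation followed by Michael addition, the reaction type by which 4-hydroxycoumarins and 4-hydroxy-2-pyrones form 3,3'-methylene-bis compounds. C3 of 5 is the enol carbon of a vinylogous acid and reacts without base, while the side-chain CH2 needs base to enolize and C5 is blocked by methyl. The strong acceptor 7 should be captured at once by a second molecule of 5, and the sparingly soluble dimer should leave the solution.

Step 5
Reactants: 8 3,3'-methylenebis[4-hydroxy-5-methyl-6-(2-oxopropyl)-2H-pyran-2-one]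
Product: 10 1,1'-[methylenebis(2,4,6-trihydroxy-5-methylbenzene-3,1-diyl)]diethanone (methylenebis(3-methylphloracetophenone)), via open-chain bis(triketo ester) 9 (not isolated)
Conditions: Mg(OMe)2 (6 equiv), MeOH, reflux, Ar; cold 1 M HCl
Reagents that add atoms: none
Why: Methoxide adds to each lactone carbonyl (C1) and opens the pyrone to the magnesium chelate of 9, in which C6 lies between the C5 and C7 carbonyl groups and is enolized with ease. The C6 enolate attacks the C1 ester in a 6-exo-trig Claisen (Dieckmann-mode) closure in ring A and independently in ring B, and loss of methoxide with tautomerization of the cyclohexane-1,3,5-trione gives the aromatic acylphloroglucinolate, so that the methanol taken up is given back and the step is a net isomerization of 8. The closest known reaction type is the Mg(OMe)2-induced isomerization of 6-(2-oxoalkyl)-4-hydroxy-2-pyrones, and the base cyclization of 3,5,7-trioxo esters, to acylphloroglucinols (biomimetic tetraketide Claisen cyclization). The usual rival, the C2-to-C7 aldol closure that leads to resorcylates, would make C2 quaternary here because C2 carries the bridge, so it cannot end in an arene and stays reversible. Cross-arm closures through C4 or C2 likewise create non-enolizable quaternary carbons that methoxide can reopen, and relactonization only returns 8, whereas aromatization and chelation of the ortho-hydroxy ketone to magnesium are irreversible, so all equilibria should drain to 10. With both C2 positions enolized as magnesium chelates a retro-Michael loss of the bridge would have to expel a doubly charged fragment, and because 10 is symmetric any bridge exchange is degenerate. No stereocentre is created, and the labile centres of 9 (C2 and C4 of each arm) vanish on aromatization. The substituent order is fixed by the chain (bridge on C2, methyl on C4, acetyl on C6), so no regiochemical choice is left to the step.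

## Compound list

1 | methyl 3-oxopentanoate | CCC(=O)CC(=O)OC | starting material
2 | N-methoxy-N-methylacetamide | CC(=O)N(C)OC | starting material
3 | methyl 4-methyl-3,5-dioxohexanoate | CC(=O)C(C)C(=O)CC(=O)OC | intermediate
4 | 4-hydroxy-5,6-dimethyl-2H-pyran-2-one | CC1=C(C)C(O)=CC(=O)O1 | intermediate
5 | 4-hydroxy-5-methyl-6-(2-oxopropyl)-2H-pyran-2-one | CC(=O)CC1=C(C)C(O)=CC(=O)O1 | intermediate
6 | formaldehyde | C=O | starting material
7 | 5-methyl-3-methylidene-6-(2-oxopropyl)pyran-2,4-dione | CC(=O)CC1=C(C)C(=O)C(=C)C(=O)O1 | intermediate
8 | 3,3'-methylenebis[4-hydroxy-5-methyl-6-(2-oxopropyl)-2H-pyran-2-one] | CC(=O)CC1=C(C)C(O)=C(CC2=C(O)C(C)=C(CC(C)=O)OC2=O)C(=O)O1 | intermediate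
9 | dimethyl 2,4-bis(2-methyl-3,5-dioxohexanoyl)pentanedioate | COC(=O)C(CC(C(=O)OC)C(=O)C(C)C(=O)CC(C)=O)C(=O)C(C)C(=O)CC(C)=O | intermediate
10 | 1,1'-[methylenebis(2,4,6-trihydroxy-5-methylbenzene-3,1-diyl)]diethanone | CC(=O)c1c(O)c(C)c(O)c(Cc2c(O)c(C)c(O)c(C(C)=O)c2O)c1O | target

## Step count and risk

Total step count: 5. Longest linear sequence: 5 (1 to 3 to 4 to 5 to 8 to 10).

**Step 5 (key step).**
- What may go wrong: the two arms of the opened chain sit on a 1,3-related pair of carbons, so a cross-arm aldol addition followed by dehydration (the cyclohexenone-forming mode of 2,4-diacylglutarates) could drain material before the Claisen closures finish.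
- Other failure modes are retro-Michael loss of the bridge from a partly protonated chain, a stall after only one of the two closures, and air oxidation of the phenolate.
- Fallback: it sets out from 5 and comes back at 10. The ring transformation is carried out before the bridge exists. Compound 5 alone is treated with Mg(OMe)2 in methanol, opens to methyl 4-methyl-3,5,7-trioxooctanoate F1 and closes to 1-(2,4,6-trihydroxy-3-methylphenyl)ethanone F2. F2 is then condensed at its single free ring position with 6 to give 10.
- The pyrone-to-arene idea is kept, and no cross-arm reaction is possible. The aldol mode is no longer blocked at C2, however, so selectivity then rests on the magnesium template alone.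

**Step 3.**
- What may go wrong: the dilithio salt of 4 may be poorly soluble, the extra 5-methyl group may slow attack at the neighbouring carbanion, and acylation on the 4-oxygen or simple proton return on quench may take over.
- Fallback: it sets out from 1 and comes back at 5. The whole chain is assembled before the lactone is closed.
- The dianion of 1 is acylated with commercial ethyl (2-methyl-1,3-dioxolan-2-yl)acetate, with extra base for the acidic product, to give methyl 4-methyl-6-(2-methyl-1,3-dioxolan-2-yl)-3,5-dioxohexanoate F3.
- DBU lactonization of F3 gives 4-hydroxy-5-methyl-6-[(2-methyl-1,3-dioxolan-2-yl)methyl]-2H-pyran-2-one F4, and dilute aqueous acid removes the ketal to give 5.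

**Step 4.**
- What may go wrong: hydroxymethylation or condensation may occur at the side-chain active methylene of 5, or a second formaldehyde unit may be taken up there, because that CH2 is flanked by a ketone and a vinylogous ester.
- Fallback: it sets out from 4 and comes back at 8. The bridge is laid down before the reactive side chain exists.
- Compound 4 is condensed with 6 to give 3,3'-methylenebis(4-hydroxy-5,6-dimethyl-2H-pyran-2-one) F5.
- F5 is deprotonated four times with lithium diisopropylamide in THF/DMPU, and both 6-methyl carbanions are acylated with 2 to give 8.

## Further compounds

F1 | step 5 | methyl 4-methyl-3,5,7-trioxooctanoate | COC(=O)CC(=O)C(C)C(=O)CC(C)=O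
F2 | step 5 | 1-(2,4,6-trihydroxy-3-methylphenyl)ethanone | CC(=O)c1c(O)c(C)c(O)cc1O
F3 | step 3 | methyl 4-methyl-6-(2-methyl-1,3-dioxolan-2-yl)-3,5-dioxohexanoate | COC(=O)CC(=O)C(C)C(=O)CC1(C)OCCO1
F4 | step 3 | 4-hydroxy-5-methyl-6-[(2-methyl-1,3-dioxolan-2-yl)methyl]-2H-pyran-2-one | CC1(CC2=C(C)C(O)=CC(=O)O2)OCCO1
F5 | step 4 | 3,3'-methylenebis(4-hydroxy-5,6-dimethyl-2H-pyran-2-one) | CC1=C(C)C(O)=C(CC2=C(O)C(C)=C(C)OC2=O)C(=O)O1
A1 | alternative 1 | 1-(2,4,6-trihydroxy-3-methylphenyl)ethanone | CC(=O)c1c(O)c(C)c(O)cc1O
A2 | alternative 1 | 2-methylbenzene-1,3,5-triol | Cc1c(O)cc(O)cc1O
A3 | alternative 1 | 2-acetyl-3,5-dihydroxy-4-methyl-6-methylidenecyclohexa-2,4-dien-1-one | CC(=O)C1=C(O)C(C)=C(O)C(=C)C1=O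
A4 | alternative 2 | nonane-3,7-dione | CCC(=O)CCCC(=O)CC
A5 | alternative 2 | malonyl dichloride | O=C(Cl)CC(=O)Cl
A6 | alternative 2 | 2,2'-methylenebis(4-methylbenzene-1,3,5-triol) | Cc1c(O)cc(O)c(Cc2c(O)cc(O)c(C)c2O)c1O
A7 | alternative 3 | 1-(2,4,6-trihydroxy-3,5-dimethylphenyl)ethanone | CC(=O)c1c(O)c(C)c(O)c(C)c1O
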